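**Retrosynthetic overview**

- The route rests on ring A. Its C1 hydroxyl has bromine exactly at the ortho carbon C2 and the para carbon C4, and the aryloxy oxygen at C6. A free phenol with C6 blocked brominates in just this pattern, so ring A can be carried as a cyclohexanone until the last step.
- The C6–O(aryl) bond is disconnected at the sp3 level: 2-chlorocyclohexanone 1 and 2,4-dibromophenol 2 give the racemic α-aryloxy ketone 3 by SN2. No aryl–oxygen coupling has to choose among four C–Br bonds.
- Last step: 3 with four equivalents of Br2 passes through the α,α'-dibromo ketone 4, loses two HBr to give 2-(2,4-dibromophenoxy)phenol 5, and is brominated twice to the target 6.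
- No ring is formed. Ring B is bought intact in 2; ring A is bought as the carbocycle of 1 and aromatised last.

Key step: step 2

Remark on the chemistry: the target has no stereocentre. Ketone 3 is used as the racemate and 4 as a mixture of diastereomers, because every sp3 centre of ring A is erased on aromatisation.

**Route**

Step 1
Reactants: 1 2-chlorocyclohexanone (racemic); 2 2,4-dibromophenol
Product: 3 rac-2-(2,4-dibromophenoxy)cyclohexan-1-one
Conditions: K2CO3 (1.5 equiv), KI (0.1 equiv), acetone, reflux; 1 used in slight excess (1.2 equiv)
Reagents that add atoms: none
Why: Williamson-type O-alkylation in which the phenoxide of 2 displaces chloride from the carbonyl-activated α-carbon of 1 by SN2 (helped by in-situ Finkelstein exchange with iodide), the weak carbonate base and the poorly basic dibromophenoxide disfavouring elimination and Favorskii rearrangement; the new stereocentre forms racemic and is erased in step 2.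

Step 2
Reactants: 3 rac-2-(2,4-dibromophenoxy)cyclohexan-1-one
Product: 6 2,4-dibromo-6-(2,4-dibromophenoxy)phenol, via 2,6-dibromo-2-(2,4-dibromophenoxy)cyclohexan-1-one 4 (not isolated), via 2-(2,4-dibromophenoxy)phenol 5 (not isolated)
Conditions: Br2 (2.05 equiv), HBr (cat.), dry ClCH2CH2Cl, 0 °C to rt; then 80 °C, N2 sweep; then Br2 (2.05 equiv), 0 °C to rt
Reagents that add atoms: bromine, BrBr
Why: Acid-catalysed enolisation should let the first two equivalents of Br2 brominate both α-carbons of the ketone (C2, which carries the aryloxy group, and C6) to give 4; on warming, the C2 bromide, an α-bromo ether, should ionise with oxygen assistance and lose a C3 proton, and the C6 bromide should then leave from the dienol of the resulting 6-bromo-2-aryloxyenone, so that two HBr are expelled and the ring arrives at phenol 5. The closest known reaction type is the bromination–dehydrobromination aromatisation of cyclohexanones to phenols, which with excess bromine is known to run on to bromophenols. No ring is closed and no stereocentre is created; the racemic centre of 3 and the mixed centres of 4 become sp2 carbons. The second two equivalents of Br2 should then enter 5 by electrophilic aromatic substitution para and ortho to the free hydroxyl (C4 and C2 of ring A), the only ortho and para sites left because C6 carries the aryloxy group. The selectivity needed is positional: ring B is deactivated by its two bromines and should stay untouched at 0 °C with bromine held to four equivalents overall, and adding the bromine in two portions keeps free Br2 away from the transient enone so that no bromine is fixed at C3 or C5. The dry, non-nucleophilic solvent keeps the α-bromo-α-aryloxy carbon of 4 from solvolysis with loss of 2,4-dibromophenol, and the deactivated ring B should not undergo acid-mediated cyclodehydration onto the ketone.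

**Compound list**

1 | 2-chlorocyclohexanone (racemic) | O=C1CCCCC1Cl | starting material
2 | 2,4-dibromophenol | Oc1ccc(Br)cc1Br | starting material
3 | rac-2-(2,4-dibromophenoxy)cyclohexan-1-one | O=C1CCCCC1Oc1ccc(Br)cc1Br | intermediate
4 | 2,6-dibromo-2-(2,4-dibromophenoxy)cyclohexan-1-one (mixture of diastereomers, not isolated) | O=C1C(Br)CCCC1(Br)Oc1ccc(Br)cc1Br | intermediate
5 | 2-(2,4-dibromophenoxy)phenol (not isolated) | Oc1ccccc1Oc1ccc(Br)cc1Br | intermediate
6 | 2,4-dibromo-6-(2,4-dibromophenoxy)phenol | Oc1c(Br)cc(Br)cc1Oc1ccc(Br)cc1Br | target

Total step count: 2
Longest linear sequence: 2

**Steps most likely to fail**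

The route has only two steps, so both are ranked. The key step is entered twice, once for each of its two separable processes.

1. Step 2, aromatisation stage. Three processes may go wrong. HBr may be lost from the α-bromo ether while free Br2 is still present, so that bromine adds to the enol-ether double bond of the 2-aryloxyenone and ends up fixed at C3. Ionisation at C2 may expel 2,4-dibromophenol. The second dehydrobromination may stall under purely acidic conditions. The fallback takes ring A as an arene from the start and makes the hydroxyl by Baeyer–Villiger oxidation. It sets out from 2. SNAr of its phenoxide on 2-fluorobenzaldehyde (K2CO3, DMF, 100 °C) should give 2-(2,4-dibromophenoxy)benzaldehyde F1. Oxidation with mCPBA in CH2Cl2 should proceed with aryl migration, favoured by the donating ortho-aryloxy group, to 2-(2,4-dibromophenoxy)phenyl formate F2. Hydrolysis with KOH in aqueous MeOH and acidification should give 5, which is isolated here. The fallback comes back to the route at 5, which is brominated with Br2 (2.05 equiv, CH2Cl2, 0 °C) as in the last stage of step 2 to give 6.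

2. Step 2, ring-bromination stage. Positional control may be lost: a third substitution may occur on ring A at C3 or C5 or on ring B at C6', or the reaction may stop after the para bromination. The fallback avoids any electrophilic bromination of the diaryl ether by carrying all four bromines in the building blocks. It sets out from 2. SNAr on 2,4-dibromo-6-fluorobenzaldehyde (K2CO3, DMF, 80 °C) should give 2,4-dibromo-6-(2,4-dibromophenoxy)benzaldehyde F3, because fluoride ortho to the formyl group is displaced far faster than the bromides. Baeyer–Villiger oxidation with mCPBA (CH2Cl2, NaHCO3 buffer) should give 2,4-dibromo-6-(2,4-dibromophenoxy)phenyl formate F4. Hydrolysis with KOH in aqueous MeOH and acidification comes back to the route at 6.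

3. Step 1. HCl may be eliminated from 1 to give cyclohexenone, the chloroketone may undergo Favorskii-type ring contraction, or the SN2 reaction may be slow because the phenoxide of 2 is hindered and weakly nucleophilic. The fallback makes the C–O bond by epoxide opening and sets the ketone afterwards. It sets out from 2. Anti opening of cyclohexene oxide by the phenoxide (Cs2CO3, DMF, 110 °C) should give rac-trans-2-(2,4-dibromophenoxy)cyclohexan-1-ol F5. Oxidation with Dess–Martin periodinane (CH2Cl2, rt) comes back to the route at 3.

**Further compounds**

F1 | step 2 | 2-(2,4-dibromophenoxy)benzaldehyde | O=Cc1ccccc1Oc1ccc(Br)cc1Br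
F2 | step 2 | 2-(2,4-dibromophenoxy)phenyl formate | O=COc1ccccc1Oc1ccc(Br)cc1Br
F3 | step 2 | 2,4-dibromo-6-(2,4-dibromophenoxy)benzaldehyde | O=Cc1c(Br)cc(Br)cc1Oc1ccc(Br)cc1Br
F4 | step 2 | 2,4-dibromo-6-(2,4-dibromophenoxy)phenyl formate | O=COc1c(Br)cc(Br)cc1Oc1ccc(Br)cc1Br
F5 | step 1 | rac-trans-2-(2,4-dibromophenoxy)cyclohexan-1-ol | O[C@@H]1CCCC[C@H]1Oc1ccc(Br)cc1Br
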